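No recipe on this card can turn the whole starting material into target, since partner is charged at 80.0% of it.

| flask | starting material | partner | time | remark |
|---|---|---|---|---|
| Tuesday's | 0.38 M | 0.304 M | 8.0 min | everything together at the start |
| Monday's | 0.38 M (fed, over 6.0 min) | 0.304 M | 8.0 min | all else is in the flask from the start; the feed brings no volume worth counting |
| Friday's | 0.38 M | 0.304 M (fed, over 6.0 min) | 8.0 min | all else is in the flask from the start; the feed brings no volume worth counting |

    starting material → open intermediate (k1 = 0.0095 s⁻¹)
    open intermediate + second intermediate → target (k2 = 0.082 M⁻¹ s⁻¹)
    2 second intermediate → homo product (k3 = 0.011 M⁻¹ s⁻¹)
    open intermediate → side product (k4 = 0.023 s⁻¹)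
    partner → second intermediate (k5 = 0.036 s⁻¹)
    crystals ⇌ target, rate k6*(cs6 - [target]) while solid is left; crystals form when [target] > cs6 (cs6 = 0.32 M, k6 = 2.8 s⁻¹)
    partner + target → over-reaction product (k7 = 0.057 M⁻¹ s⁻¹)

- the flask that comes out highest in amount of target, in percent of the starting material charged, or "all alike" when all lie within 1.5 percentage points (Tuesday's / Monday's / Friday's / all alike)
- target at the end, in percent of the starting material charged, Tuesday's
- target at the end, in percent of the starting material charged, Monday's
- target at the end, in percent of the starting material charged, Friday's

- what is said of target includes crystals
- for a step with 2 of a species take k times the square, and two of it per event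
- crystals is a solid; its amount is given per volume of the solution
- run time (Tuesday's): 8.0 min

We build the flask up one process at a time. With opening and coupling alone, partner is the limiting reagent, and target stops at that 80.0%.

Now add the leak to side product. Open intermediate has two exits, and their race has a crossing. We call it c×: the c(second intermediate) at which coupling and leak run equally fast, the leak constant over the coupling constant, 0.280 M. At any moment the share of open intermediate that becomes target is c/(c + c×), with c for c(second intermediate). This is a selectivity factor written as a concentration.

The partner charge stands barely above the crossing. Put that whole charge in as second intermediate and the share is 52.0%, a ceiling for Tuesday's. But coupling uses second intermediate up. Taking half the charge as a mean, we get 35.1% for Tuesday's.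

Next add the release of second intermediate from partner. Its half-life, 0.321 min, is shorter than the 1.2 min of starting material, so on Tuesday's the mate is ready early. On Friday's the feed runs much longer than that half-life, so the feed sets the supply instead. At that same 1.2 min the feed has delivered 0.0616 M of partner, well below the crossing, so we reckon a share of 18.0% for Friday's.

Last comes the homo step. Its first half-life at full charge, 2.49 min, is shorter than the feed. On Monday's, then, second intermediate waits and dimerises, and we place Monday's below Tuesday's without a figure. The same step lowers our Tuesday's number by an amount we did not reckon.

The forecast names Tuesday's, with 29.5% for Tuesday's, 24% for Monday's and 16% for Friday's, on the ground that “all-at-once charging overlaps them best”. Our figures for Tuesday's and Friday's stand above its numbers for those flasks.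

The simulation gives 30.6% for Tuesday's, 21.9% for Monday's and 12.6% for Friday's. So Tuesday's is highest, and the forecast held.

Strike out the leak and the gap between Tuesday's and Friday's shrinks from 18 percentage points to 3.4 points. The leak is thus the largest single effect on that gap, though not the whole reason. The crossing shows where Friday's leak happens: half of its turnover is done by 1.73 min, when the feed has brought in 0.0875 M of partner, less than c×.

A neighbour of Friday's holds 0.076 M of partner. Reckoned as for Friday's, the feed has delivered 0.0154 M at 1.2 min, far under c×, so the share comes to 5.21%. The simulation gives 5.02%.

All constants come from no measurement; no experiment stands behind them.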